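**Assumption (remark on the chemistry):** the SMILES is read literally, so H‑5 and the C10 methyl are cis (a cis‑fused 5‑epi‑labdane, 4S,5S,9S,10R). Labdane numbering is used for positions throughout (ring A C1–C5/C10, ring B C5–C10, side chain C11–C16, exocyclic methylene C17, ester carbon C19, angular methyl C20); β is the face of C20.

## Structural features

The target is a decalin (ring A: C1–C5, C10; ring B: C5–C10) with a methyl and a methyl ester on C4, an angular methyl on C10, an exocyclic methylene on C8 and a five‑carbon chain on C9. The four stereocentres form one chain, C4–C5–C10–C9, in which the quaternary carbons C4 and C10 flank the C5 methine. H‑5 lies on the same face as the C10 methyl, so the rings are cis‑fused, and the ester on C4, H‑5, the C10 methyl and the C9 chain are all β. The side chain ends in an (E)‑2‑substituted but‑2‑ene‑1,4‑diol in which C12 is cis to C15; the two CH2OH groups are trans, so reduction of a butenolide cannot deliver it. Fragile elements are the 1,1‑disubstituted C8=C17 alkene next to C9–H (acid isomerisation), the allylic diol, the ester, and C9 whenever C8 is a ketone. The real difficulty is the cis ring fusion between two quaternary carbons together with the 1,3‑cis relation of ester and angular methyl; trans‑labdane chiral pool materials, E‑polyene cyclisations and dissolving‑metal reductions all deliver 5α‑H. The key step exploits ring A: CO2Me on C4, H on C5 and CH3 on C10 are mutually cis, which is the endo pattern of a [4+2] adduct between a C4=C5 (E)‑2‑methylenoate and a C10=C1–C2=C3 diene. If the four carbons C6–C9 of ring B tether C5 to the Z position of C10, the cis fusion is enforced by geometry.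

## Logic of the disconnections

**30 ⇒ 29 ⇒ 23 + 27.** The two O–Si bonds are cut first, then the C12–C13 sp3–sp2 bond. This takes the only side‑chain olefin geometry out of the core synthesis, because 27 carries it ready‑made. The forward coupling must retain the geometry of 27 and tolerate the ester and the C8=C17 alkene.

**23 ⇒ 22 ⇒ 21 ⇒ 20.** C12–I goes back to C12–OH, C8=C17 to a C8 ketone, and the ketone to the C8 carbinol of 20. These are functional‑group changes only, but they set the order: the C8 oxygen must be gone before C12 becomes an electrophile, or a tetrahydrofuran would form. The forward steps must oxidise the secondary C8–OH beside the primary C12–OH and must not epimerise C9.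

**20 ⇒ 19.** Two H atoms on C1/C2 and two O‑benzyl bonds are removed retrosynthetically. This reveals the C1=C2 alkene of 19, the retron of a Diels–Alder reaction, at no stereochemical cost because C1–C3 are methylenes.

**19 ⇒ 18 (key).** Bonds C5–C10 and C3–C4 are cut. Both rings open at once to the acyclic triene 18. C4, C5 and C10 cease to be stereocentres and become alkene geometry, (E) at C4=C5 and (Z) at C10=C1, so that only C8 and C9 remain. The forward step must run through the single cis‑fused, ester‑endo transition state on one diene face and must outrun a sigmatropic hydrogen shift of the Z‑diene.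

**18 ⇒ 17 ⇒ 16.** The C4=C5 bond is cut (carbonyl olefination) and the C5 aldehyde is masked as its acetal. The dienophile thus arrives last from a commercial ylide. The olefination must be E‑selective and the unmasking must spare the diene.

**16 ⇒ 15 ⇒ 13 ⇒ 12.** The O8–benzyl bond and the C2=C3 bond are cut, and the lactol 13 is traced to the lactone 12. The six‑membered ring of 12 ties C2 to O‑8 and so fixes C9 and C2 cis on C10=C1, which turns the awkward Z‑trisubstituted diene into a ring problem. The ring‑opened enal must be methylenated before it can isomerise.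

**12 ⇒ 11 ⇒ 9 ⇒ 8.** The C10–CH3 bond is cut back to the enol triflate 11, then the C1–C10 bond (Claisen‑type lactonisation) back to the acetate 9 and the alcohol 8. The lactone carbons C1/C2 then come from an acetyl group and the auxiliary is released in the same operation. The cyclisation must not touch C9–H.

**8 ⇒ 4 + 6.** The C8–C9 bond is cut (aldol). This is the only step that needs external asymmetric induction: it sets C9, which later controls C4, C5 and C10, and C8, which is later destroyed. It must give the syn adduct so that O‑8 is equatorial in the cycloaddition.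

**Starting materials.** 4 comes from 1 and 2 by N‑acylation, 6 from 5 by partial reduction, and 27 from 24 through 26.

## Other disconnections considered

**Alternative 1:** (the first that comes to mind) cut C1–C10 and C4–C5 of ring A and add H‑5 afterwards. Forward: Robinson annulation to the enone ester A1, deconjugative C4‑methylation to the Δ5 keto ester A2, then hydrogenation of C5=C6. The hydrogen would have to arrive on the β face, which carries both the axial C10 methyl and the C4 ester, so the cis fusion would rest on a directing‑group tactic rather than on the skeleton. The C4/C10 relation would rest on a substrate‑controlled alkylation. A2 also carries two carbonyls (C3, C9) that must be removed or homologated. The chosen plan sets C4, C5 and C10 in one step from olefin geometry and carries no superfluous oxygen in ring A.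

**Alternative 2:** cut C4–C5 and C9–C10. Forward: cationic bicyclisation of the acyclic (Z,Z)‑trienyl allylsilane A3 to the cis‑decalin A4, relying on anti addition across a (Z)‑C5=C10 olefin. The tertiary C10 cation is stabilised enough to live between the two ring closures, so the cis outcome could leak to trans. The C19 substituent would have to sit axial, 1,3 to the C10 methyl, in the transition state. Absolute control would need a chiral initiator, and A3 itself needs three stereodefined trisubstituted olefins. The pericyclic step of the chosen plan is stereospecific by mechanism rather than by conformational preference.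

**Alternative 3:** cut C5–C6 and C9–C10 of ring B. Forward: intermolecular Diels–Alder union of the ring‑A enone A5 with the silyloxy diene A6 to the cis‑octalone A7. Cis fusion is automatic, but the face of A5 is distinguished only by CH3 versus CO2Me on C4 (similar size), so the C4/C5 relation is not secured. The regiochemistry that joins C9 to C10 places the oxygen on C7 rather than C8. A7 would then need removal of the C1 and C7 oxygens and a Δ7 to 8(17) transposition. The chosen plan avoids all three corrections and derives the C4/C5 relation from E geometry.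

Key step: step 12

## Steps

Step 1
Reactants: 1 4-(benzyloxy)butanoic acid; 2 (S)-4-benzyloxazolidin-2-one
Product: 4 (S)-4-benzyl-3-[4-(benzyloxy)butanoyl]oxazolidin-2-one, via mixed pivalic anhydride 3 (not isolated)
Conditions: PivCl, Et3N, THF, −20 °C; then LiCl, 2, −20 → 23 °C
Reagents that add atoms: none
Why: Mixed‑anhydride N‑acylation; the LiCl‑activated oxazolidinone attacks the unhindered carbonyl of the pivalic anhydride. No stereocentre is formed.

Step 2
Reactants: 5 methyl 4,4-dimethoxybutanoate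
Product: 6 4,4-dimethoxybutanal
Conditions: DIBAL-H (1.05 equiv), CH2Cl2, −78 °C; Rochelle salt
Reagents that add atoms: none
Why: Partial DIBAL reduction of an ester; the aluminium hemiacetal is stable at −78 °C and releases the aldehyde on work‑up. The acetal is inert.

Step 3
Reactants: 4 (S)-4-benzyl-3-[4-(benzyloxy)butanoyl]oxazolidin-2-one; 6 4,4-dimethoxybutanal
Product: 8 (S)-4-benzyl-3-[(2S,3R)-2-[2-(benzyloxy)ethyl]-3-hydroxy-6,6-dimethoxyhexanoyl]oxazolidin-2-one, via dibutylboron Z-enolate 7 (not isolated)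
Conditions: Bu2BOTf, Et3N, CH2Cl2, −78 → 0 °C; 6, −78 → 0 °C; pH 7 buffer, MeOH, H2O2
Reagents that add atoms: none
Why: Evans syn‑aldol reaction; the Z(O)‑boron enolate reacts through a chair Zimmerman–Traxler transition state on the face away from the auxiliary benzyl group, which sets C9 (2S) and C8 (3R) syn. C9 is the stereocentre that later controls C4, C5 and C10.

Step 4
Reactants: 8 (S)-4-benzyl-3-[(2S,3R)-2-[2-(benzyloxy)ethyl]-3-hydroxy-6,6-dimethoxyhexanoyl]oxazolidin-2-one
Product: 9 (S)-4-benzyl-3-[(2S,3R)-3-acetoxy-2-[2-(benzyloxy)ethyl]-6,6-dimethoxyhexanoyl]oxazolidin-2-one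
Conditions: Ac2O, Et3N, DMAP (cat.), CH2Cl2, 0 → 23 °C
Reagents that add atoms: acetic anhydride CC(=O)OC(C)=O
Why: DMAP‑catalysed O‑acylation; the acetate supplies C1 and C2 and its enolate closes the lactone in step 5.

Step 5
Reactants: 9 (S)-4-benzyl-3-[(2S,3R)-3-acetoxy-2-[2-(benzyloxy)ethyl]-6,6-dimethoxyhexanoyl]oxazolidin-2-one
Product: 11 (5S,6R)-5-[2-(benzyloxy)ethyl]-6-(3,3-dimethoxypropyl)-2-oxo-5,6-dihydro-2H-pyran-4-yl trifluoromethanesulfonate, via potassium pyranone enolate 10 (not isolated)
Conditions: KHMDS (2.1 equiv), THF, −78 °C; then PhNTf2, −78 → 0 °C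
Reagents that add atoms: N-phenylbis(trifluoromethanesulfonimide) O=S(=O)(N(c1ccccc1)S(=O)(=O)C(F)(F)F)C(F)(F)F
Why: Intramolecular Claisen (Dieckmann‑type) condensation; the acetate enolate attacks the exocyclic imide carbonyl (C10), the oxazolidinone leaves, and the β‑keto‑δ‑lactone enolate is O‑triflated in the same flask. The α‑branched imide C9–H is not removed (A(1,3) strain), so the cis‑5,6 relation from the syn aldol should be kept.

Step 6
Reactants: 11 (5S,6R)-5-[2-(benzyloxy)ethyl]-6-(3,3-dimethoxypropyl)-2-oxo-5,6-dihydro-2H-pyran-4-yl trifluoromethanesulfonate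
Product: 12 (5R,6R)-5-[2-(benzyloxy)ethyl]-6-(3,3-dimethoxypropyl)-4-methyl-5,6-dihydro-2H-pyran-2-one
Conditions: MeMgBr, Fe(acac)3 (5 mol %), THF/NMP, −30 °C
Reagents that add atoms: methylmagnesium bromide C[Mg]Br
Why: Iron‑catalysed cross‑coupling of an alkenyl triflate with a Grignard reagent; it should be much faster than addition to the lactone at −30 °C. It installs C20 on C10 while the ring holds C9 and C2 cis across C10=C1.

Step 7
Reactants: 12 (5R,6R)-5-[2-(benzyloxy)ethyl]-6-(3,3-dimethoxypropyl)-4-methyl-5,6-dihydro-2H-pyran-2-one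
Product: 13 (5R,6R)-5-[2-(benzyloxy)ethyl]-6-(3,3-dimethoxypropyl)-4-methyl-5,6-dihydro-2H-pyran-2-ol
Conditions: DIBAL-H (1.1 equiv), CH2Cl2, −78 °C
Reagents that add atoms: none
Why: Lactone‑to‑lactol reduction with DIBAL at low temperature; the anomeric centre (both epimers) is lost in step 8.

Step 8
Reactants: 13 (5R,6R)-5-[2-(benzyloxy)ethyl]-6-(3,3-dimethoxypropyl)-4-methyl-5,6-dihydro-2H-pyran-2-ol
Product: 15 (4R,5R,6Z)-5-[2-(benzyloxy)ethyl]-1,1-dimethoxy-6-methylnona-6,8-dien-4-ol, via ring-opened Z-hydroxy enal 14 (not isolated)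
Conditions: Ph3PCH3Br, KOtBu, THF, 0 → 23 °C
Reagents that add atoms: methyltriphenylphosphonium bromide C[P+](c1ccccc1)(c1ccccc1)c1ccccc1.[Br-]
Why: Wittig methylenation of a lactol through its open hydroxy‑enal tautomer. Because the enal comes from a six‑membered ring, C9 and the new vinyl group are cis on C10=C1, giving the (Z)‑diene.

Step 9
Reactants: 15 (4R,5R,6Z)-5-[2-(benzyloxy)ethyl]-1,1-dimethoxy-6-methylnona-6,8-dien-4-ol
Product: 16 (4R,5R,6Z)-4-(benzyloxy)-5-[2-(benzyloxy)ethyl]-1,1-dimethoxy-6-methylnona-6,8-diene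
Conditions: NaH, BnBr, Bu4NI (cat.), THF/DMF, 0 → 23 °C
Reagents that add atoms: benzyl bromide BrCc1ccccc1
Why: Williamson etherification; the ether keeps O‑8 from adding to the enoate made in step 11 (5‑exo oxa‑Michael) and is removed for free in step 13.

Step 10
Reactants: 16 (4R,5R,6Z)-4-(benzyloxy)-5-[2-(benzyloxy)ethyl]-1,1-dimethoxy-6-methylnona-6,8-diene
Product: 17 (4R,5R,6Z)-4-(benzyloxy)-5-[2-(benzyloxy)ethyl]-6-methylnona-6,8-dienal
Conditions: PPTS (0.2 equiv), acetone/H2O 9:1, 45 °C
Reagents that add atoms: water O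
Why: Mild acid‑catalysed acetal hydrolysis; benzyl ethers and the diene should tolerate buffered pyridinium acid.

Step 11
Reactants: 17 (4R,5R,6Z)-4-(benzyloxy)-5-[2-(benzyloxy)ethyl]-6-methylnona-6,8-dienal
Product: 18 methyl (2E,6R,7R,8Z)-6-(benzyloxy)-7-[2-(benzyloxy)ethyl]-2,8-dimethylundeca-2,8,10-trienoate
Conditions: Ph3P=C(CH3)CO2Me, CH2Cl2, 40 °C
Reagents that add atoms: methyl 2-(triphenylphosphoranylidene)propanoate COC(=O)C(C)=P(c1ccccc1)(c1ccccc1)c1ccccc1
Why: Wittig olefination with a stabilised ylide, which gives the (E)‑2‑methylenoate; CO2Me ends up trans to C6, as the cycloaddition requires.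

Step 12
Reactants: 18 methyl (2E,6R,7R,8Z)-6-(benzyloxy)-7-[2-(benzyloxy)ethyl]-2,8-dimethylundeca-2,8,10-trienoate
Product: 19 methyl (1S,4aS,5R,6R,8aS)-6-(benzyloxy)-5-[2-(benzyloxy)ethyl]-1,4a-dimethyl-1,2,4a,5,6,7,8,8a-octahydronaphthalene-1-carboxylate
Conditions: PhMe (5 mM), BHT (0.1 equiv), sealed tube, 170 °C
Reagents that add atoms: none
Why: Intramolecular Diels–Alder reaction (type 1, 1,7,9‑decatriene class; the closest known reaction type is the thermal cyclisation of deca‑2,7,9‑trienoates, where a diene tethered through its Z position gives only cis‑fused bicycles): a concerted suprafacial [4+2] between the (E)‑2‑methylenoate C4=C5 and the diene C10=C1–C2=C3 forms C3–C4 and C5–C10. Ring A closes as the six‑membered cycloadduct ring (cyclohexene, C1=C2), and ring B closes at the same moment as the six‑membered ring of the four‑carbon tether C6–C9, fused through the new C5–C10 bond. For C5 and C10, the tether sits on the Z position of C10, so only the transition state with C6 exo can be reached and H‑5 must end up cis to the C10 methyl. For C4, the E geometry of the dienophile is carried over suprafacially, so CO2Me stays cis to H‑5 (the endo orientation of the ester) and the C4 methyl cis to C6, which is 4β‑CO2Me/4α‑CH3. The absolute sense comes from C9: A(1,3) strain with the C2 vinyl group of the (Z)‑diene keeps C9–H in the diene plane, C8 leads the tether to one face and the C11 chain blocks the other. The tether folds as a chair with C11 and the 8‑OBn group equatorial, which gives the 9β chain cis to the C10 methyl. The selectivities needed are therefore one diene face, secured by C9, and cycloaddition ahead of a [1,5]‑H shift from C9 to C3, which is helped by the in‑plane (misaligned) C9–H, high dilution and BHT. No new stereocentre depends on reagent control.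

Step 13
Reactants: 19 methyl (1S,4aS,5R,6R,8aS)-6-(benzyloxy)-5-[2-(benzyloxy)ethyl]-1,4a-dimethyl-1,2,4a,5,6,7,8,8a-octahydronaphthalene-1-carboxylate
Product: 20 methyl (1S,4aS,5R,6R,8aS)-6-hydroxy-5-(2-hydroxyethyl)-1,4a-dimethyldecahydronaphthalene-1-carboxylate
Conditions: H2 (1 atm), Pd(OH)2/C, EtOAc/MeOH, 23 °C
Reagents that add atoms: none
Why: Catalytic hydrogenation of the cis‑disubstituted C1=C2 bond with concurrent hydrogenolysis of both benzyl ethers; no stereocentre is at stake because C1–C3 are methylenes.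

Step 14
Reactants: 20 methyl (1S,4aS,5R,6R,8aS)-6-hydroxy-5-(2-hydroxyethyl)-1,4a-dimethyldecahydronaphthalene-1-carboxylate
Product: 21 methyl (1S,4aS,5R,8aS)-5-(2-hydroxyethyl)-1,4a-dimethyl-6-oxodecahydronaphthalene-1-carboxylate
Conditions: NaOCl (aq., 1.1 equiv), AcOH, 0 → 23 °C
Reagents that add atoms: none
Why: Hypochlorite oxidation in acetic acid, which oxidises secondary alcohols much faster than primary ones; the ketone formed equilibrates with its five‑membered hemiketal, which further shields the primary hydroxyl.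

Step 15
Reactants: 21 methyl (1S,4aS,5R,8aS)-5-(2-hydroxyethyl)-1,4a-dimethyl-6-oxodecahydronaphthalene-1-carboxylate
Product: 22 methyl (1S,4aR,5S,8aS)-5-(2-hydroxyethyl)-1,4a-dimethyl-6-methylidenedecahydronaphthalene-1-carboxylate
Conditions: Ph3PCH3Br (4 equiv), KOtBu (3.8 equiv), THF, 0 → 45 °C
Reagents that add atoms: methyltriphenylphosphonium bromide C[P+](c1ccccc1)(c1ccccc1)c1ccccc1.[Br-]
Why: Wittig methylenation with excess ylide (one equivalent is consumed as the alkoxide). Enolisation towards C9 is disfavoured next to the quaternary C10, so the C9 configuration should be retained, and the hindered tertiary ester is inert.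

Step 16
Reactants: 22 methyl (1S,4aR,5S,8aS)-5-(2-hydroxyethyl)-1,4a-dimethyl-6-methylidenedecahydronaphthalene-1-carboxylate
Product: 23 methyl (1S,4aR,5S,8aS)-5-(2-iodoethyl)-1,4a-dimethyl-6-methylidenedecahydronaphthalene-1-carboxylate
Conditions: I2, PPh3, imidazole, CH2Cl2, 0 °C
Reagents that add atoms: iodine II
Why: Appel‑type iodination of a primary alcohol by SN2 displacement of the alkoxyphosphonium; no oxygen nucleophile remains on C8, so cyclic ether formation is excluded.

Step 17
Reactants: 24 but-2-yne-1,4-diol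
Product: 26 (Z)-2-iodobut-2-ene-1,4-diol, via cyclic alkenylalanate 25 (not isolated)
Conditions: Red-Al (2.2 equiv), THF, 0 → 23 °C; then I2, THF, −78 → 0 °C
Reagents that add atoms: iodine II
Why: Hydroxyl‑directed trans‑hydroalumination of the alkyne, then iodinolysis of the C–Al bond with retention. H and I end up trans, so the two CH2OH groups are trans, as in the target side chain.

Step 18
Reactants: 26 (Z)-2-iodobut-2-ene-1,4-diol
Product: 27 (Z)-1,4-bis(tert-butyldimethylsilyloxy)-2-iodobut-2-ene
Conditions: TBSCl (2.4 equiv), imidazole, DMF, 23 °C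
Reagents that add atoms: tert-butyldimethylsilyl chloride CC(C)(C)[Si](C)(C)Cl
Why: Standard silylation of two primary alcohols; it masks the acidic protons for the organozinc coupling.

Step 19
Reactants: 23 methyl (1S,4aR,5S,8aS)-5-(2-iodoethyl)-1,4a-dimethyl-6-methylidenedecahydronaphthalene-1-carboxylate; 27 (Z)-1,4-bis(tert-butyldimethylsilyloxy)-2-iodobut-2-ene
Product: 29 methyl (1S,4aR,5S,8aS)-5-[(3E)-5-[(tert-butyldimethylsilyl)oxy]-3-{[(tert-butyldimethylsilyl)oxy]methyl}pent-3-en-1-yl]-1,4a-dimethyl-6-methylidenedecahydronaphthalene-1-carboxylate, via alkylzinc iodide 28 (not isolated)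
Conditions: Zn dust (TMSCl/BrCH2CH2Br‑activated), LiCl, THF, 40 °C; then 27, Pd(dppf)Cl2 (5 mol %), THF, 50 °C
Reagents that add atoms: none
Why: Negishi sp3–sp2 coupling; zinc inserts into the primary iodide and the alkylzinc couples with the alkenyl iodide with retention of its geometry (C12 cis to C15). The ester and the exocyclic alkene are tolerated, and dppf suppresses β‑hydride elimination.

Step 20
Reactants: 29 methyl (1S,4aR,5S,8aS)-5-[(3E)-5-[(tert-butyldimethylsilyl)oxy]-3-{[(tert-butyldimethylsilyl)oxy]methyl}pent-3-en-1-yl]-1,4a-dimethyl-6-methylidenedecahydronaphthalene-1-carboxylate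
Product: 30 methyl (1S,4aR,5S,8aS)-5-[(3E)-5-hydroxy-3-(hydroxymethyl)pent-3-en-1-yl]-1,4a-dimethyl-6-methylidenedecahydronaphthalene-1-carboxylate
Conditions: TBAF (2.5 equiv), THF, 0 → 23 °C
Reagents that add atoms: none
Why: Fluoride desilylation of both silyl ethers under non‑acidic conditions, which should leave the exocyclic alkene, the trisubstituted alkene and the ester untouched.

## Compound list

1 | 4-(benzyloxy)butanoic acid | OC(=O)CCCOCc1ccccc1 | starting material
2 | (S)-4-benzyloxazolidin-2-one | O=C1OC[C@H](Cc2ccccc2)N1 | starting material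
3 | 4-(benzyloxy)butanoic pivalic anhydride | CC(C)(C)C(=O)OC(=O)CCCOCc1ccccc1 | intermediate (not isolated)
4 | (S)-4-benzyl-3-[4-(benzyloxy)butanoyl]oxazolidin-2-one | O=C(CCCOCc1ccccc1)N1[C@@H](Cc2ccccc2)COC1=O | intermediate
5 | methyl 4,4-dimethoxybutanoate | COC(=O)CCC(OC)OC | starting material
6 | 4,4-dimethoxybutanal | O=CCCC(OC)OC | intermediate
7 | dibutylboron (Z)-enolate of 4 | CCCCB(CCCC)O/C(=C\CCOCc1ccccc1)N1[C@@H](Cc2ccccc2)COC1=O | intermediate (not isolated)
8 | (S)-4-benzyl-3-[(2S,3R)-2-[2-(benzyloxy)ethyl]-3-hydroxy-6,6-dimethoxyhexanoyl]oxazolidin-2-one | O=C(N1[C@@H](Cc2ccccc2)COC1=O)[C@@H](CCOCc3ccccc3)[C@H](O)CCC(OC)OC | intermediate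
9 | (S)-4-benzyl-3-[(2S,3R)-3-acetoxy-2-[2-(benzyloxy)ethyl]-6,6-dimethoxyhexanoyl]oxazolidin-2-one | O=C(N1[C@@H](Cc2ccccc2)COC1=O)[C@@H](CCOCc3ccccc3)[C@H](OC(C)=O)CCC(OC)OC | intermediate
10 | potassium (5S,6R)-5-[2-(benzyloxy)ethyl]-6-(3,3-dimethoxypropyl)-2-oxo-5,6-dihydro-2H-pyran-4-olate | O=C1C=C([O-])[C@@H](CCOCc2ccccc2)[C@@H](CCC(OC)OC)O1.[K+] | intermediate (not isolated)
11 | (5S,6R)-5-[2-(benzyloxy)ethyl]-6-(3,3-dimethoxypropyl)-2-oxo-5,6-dihydro-2H-pyran-4-yl trifluoromethanesulfonate | O=C1C=C(OS(=O)(=O)C(F)(F)F)[C@@H](CCOCc2ccccc2)[C@@H](CCC(OC)OC)O1 | intermediate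
12 | (5R,6R)-5-[2-(benzyloxy)ethyl]-6-(3,3-dimethoxypropyl)-4-methyl-5,6-dihydro-2H-pyran-2-one (5,6-cis) | O=C1C=C(C)[C@@H](CCOCc2ccccc2)[C@@H](CCC(OC)OC)O1 | intermediate
13 | (5R,6R)-5-[2-(benzyloxy)ethyl]-6-(3,3-dimethoxypropyl)-4-methyl-5,6-dihydro-2H-pyran-2-ol (both C2 epimers) | OC1C=C(C)[C@@H](CCOCc2ccccc2)[C@@H](CCC(OC)OC)O1 | intermediate
14 | (2Z,4R,5R)-4-[2-(benzyloxy)ethyl]-5-hydroxy-8,8-dimethoxy-3-methyloct-2-enal | O=C/C=C(C)\[C@@H](CCOCc1ccccc1)[C@H](O)CCC(OC)OC | intermediate (not isolated)
15 | (4R,5R,6Z)-5-[2-(benzyloxy)ethyl]-1,1-dimethoxy-6-methylnona-6,8-dien-4-ol | C=C/C=C(C)\[C@@H](CCOCc1ccccc1)[C@H](O)CCC(OC)OC | intermediate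
16 | (4R,5R,6Z)-4-(benzyloxy)-5-[2-(benzyloxy)ethyl]-1,1-dimethoxy-6-methylnona-6,8-diene | C=C/C=C(C)\[C@@H](CCOCc1ccccc1)[C@H](OCc1ccccc1)CCC(OC)OC | intermediate
17 | (4R,5R,6Z)-4-(benzyloxy)-5-[2-(benzyloxy)ethyl]-6-methylnona-6,8-dienal | C=C/C=C(C)\[C@@H](CCOCc1ccccc1)[C@H](OCc1ccccc1)CCC=O | intermediate
18 | methyl (2E,6R,7R,8Z)-6-(benzyloxy)-7-[2-(benzyloxy)ethyl]-2,8-dimethylundeca-2,8,10-trienoate | C=C/C=C(C)\[C@@H](CCOCc1ccccc1)[C@H](OCc1ccccc1)CC/C=C(\C)C(=O)OC | intermediate
19 | methyl (1S,4aS,5R,6R,8aS)-6-(benzyloxy)-5-[2-(benzyloxy)ethyl]-1,4a-dimethyl-1,2,4a,5,6,7,8,8a-octahydronaphthalene-1-carboxylate (cis-fused; 4β-CO2Me, 5β-H, 10β-CH3, 9β-chain, 8α-OBn, Δ1) | O(Cc1ccccc1)[C@@H]1CC[C@H]2[C@](C)(C=CC[C@]2(C)C(=O)OC)[C@H]1CCOCc1ccccc1 | intermediate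
20 | methyl (1S,4aS,5R,6R,8aS)-6-hydroxy-5-(2-hydroxyethyl)-1,4a-dimethyldecahydronaphthalene-1-carboxylate | O[C@@H]1CC[C@H]2[C@](C)(CCC[C@]2(C)C(=O)OC)[C@H]1CCO | intermediate
21 | methyl (1S,4aS,5R,8aS)-5-(2-hydroxyethyl)-1,4a-dimethyl-6-oxodecahydronaphthalene-1-carboxylate | O=C1CC[C@H]2[C@](C)(CCC[C@]2(C)C(=O)OC)[C@H]1CCO | intermediate
22 | methyl (1S,4aR,5S,8aS)-5-(2-hydroxyethyl)-1,4a-dimethyl-6-methylidenedecahydronaphthalene-1-carboxylate | C=C1CC[C@H]2[C@](C)(CCC[C@]2(C)C(=O)OC)[C@H]1CCO | intermediate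
23 | methyl (1S,4aR,5S,8aS)-5-(2-iodoethyl)-1,4a-dimethyl-6-methylidenedecahydronaphthalene-1-carboxylate | C=C1CC[C@H]2[C@](C)(CCC[C@]2(C)C(=O)OC)[C@H]1CCI | intermediate
24 | but-2-yne-1,4-diol | OCC#CCO | starting material
25 | disodium cyclic alkenylalanate (2,5-dihydro-1,2-oxaluminole formed by trans-hydroalumination) | [Na+].[Na+].COCCO[Al-]1(OCCOC)OCC=C1CO[AlH-](OCCOC)OCCOC | intermediate (not isolated)
26 | (Z)-2-iodobut-2-ene-1,4-diol | OC/C=C(\I)CO | intermediate
27 | (Z)-1,4-bis(tert-butyldimethylsilyloxy)-2-iodobut-2-ene | CC(C)(C)[Si](C)(C)OC/C=C(\I)CO[Si](C)(C)C(C)(C)C | intermediate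
28 | alkylzinc iodide derived from 23 | C=C1CC[C@H]2[C@](C)(CCC[C@]2(C)C(=O)OC)[C@H]1CC[Zn]I | intermediate (not isolated)
29 | methyl (1S,4aR,5S,8aS)-5-[(3E)-5-[(tert-butyldimethylsilyl)oxy]-3-{[(tert-butyldimethylsilyl)oxy]methyl}pent-3-en-1-yl]-1,4a-dimethyl-6-methylidenedecahydronaphthalene-1-carboxylate | C=C1CC[C@H]2[C@](C)(CCC[C@]2(C)C(=O)OC)[C@H]1CC/C(=C\CO[Si](C)(C)C(C)(C)C)CO[Si](C)(C)C(C)(C)C | intermediate
30 | methyl (1S,4aR,5S,8aS)-5-[(3E)-5-hydroxy-3-(hydroxymethyl)pent-3-en-1-yl]-1,4a-dimethyl-6-methylidenedecahydronaphthalene-1-carboxylate | C=C1CC[C@H]2[C@](C)(CCC[C@]2(C)C(=O)OC)[C@H]1CC/C(=C\CO)CO | target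

## Step count and least certain steps

Total: 20 steps. Longest linear sequence: 17 steps (1, 3–16, 19, 20).

**Step 12 (key step).** Most likely failure: the cycloaddition forms two quaternary centres and needs the strained s‑cis form of a Z‑diene, so it may be slow enough that a [1,5]‑hydrogen shift from C9 to C3 (loss of the C9 stereocentre and of the diene) or diene oligomerisation competes at 170 °C. Fallback (from 17, returning at 19): olefinate 17 with 2‑(triphenylphosphoranylidene)propanal to the (2E)‑enal F1. Cyclise its Me2AlCl complex at −78 °C to the cis‑fused aldehyde F2; the Lewis‑acid‑bound enal is a far stronger dienophile, so the same geometric control operates well below the temperature of the hydrogen shift. Oxidise with NaClO2/NaH2PO4/2‑methyl‑2‑butene to the acid F3 and esterify with TMSCHN2 in MeOH to 19.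

**Step 5.** Most likely failure: enolisation on the imide side with β‑elimination of acetate, or incomplete O‑triflation of the stabilised enolate in the presence of the oxazolidinone anion. Fallback (from 8, returning at 11): transaminate 8 with Me3Al/MeNHOMe·HCl to the Weinreb amide F4, add excess lithium enolate of methyl acetate to give the δ‑hydroxy‑β‑keto ester F5, lactonise with K2CO3 in MeOH (then NaH2PO4) to the 4‑hydroxy‑5,6‑dihydropyranone F6, and triflate with Tf2O/Et3N at −78 °C to 11.

**Step 8.** Most likely failure: under the basic ylide the ring‑opened Z‑enal may isomerise to the E‑enal or lose the C9 configuration by γ‑deprotonation before it is methylenated. Fallback (from 12, returning at 16): open 12 with Me3Al/MeNHOMe·HCl to the (Z)‑hydroxy Weinreb amide F7. Benzylate under neutral conditions (2‑benzyloxy‑1‑methylpyridinium triflate, MgO) to the benzyl ether F8. Reduce with DIBAL‑H at −78 °C to the (Z)‑enal F9, which carries no alkoxide, and methylenate with salt‑free Ph3P=CH2 at −78 °C to 16.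

**Step 14.** Most likely failure: competing oxidation of the primary alcohol, whose aldehyde would close onto O‑8 and be oxidised on to a lactone. Fallback (from 20, returning at 22): silylate the primary hydroxyl selectively (TBSCl, imidazole, 0 °C) to the mono‑silyl ether F10, oxidise with Dess–Martin periodinane to the ketone F11, methylenate (Ph3P=CH2) to the alkene F12 and desilylate with TBAF to 22.

**Step 15.** Most likely failure: sluggish olefination because the hemiketal masks the ketone, with slow enolisation towards C9 and partial epimerisation under prolonged basic conditions. Fallback (from 21, returning at 22): Peterson olefination; add Me3SiCH2Li/CeCl3 (weakly basic organocerium) to obtain the β‑hydroxysilane F13 and eliminate with KH in THF to 22.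

## Further compounds

F1 | step 12 | (2E,6R,7R,8Z)-6-(benzyloxy)-7-[2-(benzyloxy)ethyl]-2,8-dimethylundeca-2,8,10-trienal | C=C/C=C(C)\[C@@H](CCOCc1ccccc1)[C@H](OCc1ccccc1)CC/C=C(\C)C=O
F2 | step 12 | cis-fused 6-(benzyloxy)-5-[2-(benzyloxy)ethyl]-1,4a-dimethyl-1,2,4a,5,6,7,8,8a-octahydronaphthalene-1-carbaldehyde (configuration as in 19) | O(Cc1ccccc1)[C@@H]1CC[C@H]2[C@](C)(C=CC[C@]2(C)C=O)[C@H]1CCOCc1ccccc1
F3 | step 12 | cis-fused 6-(benzyloxy)-5-[2-(benzyloxy)ethyl]-1,4a-dimethyl-1,2,4a,5,6,7,8,8a-octahydronaphthalene-1-carboxylic acid (configuration as in 19) | O(Cc1ccccc1)[C@@H]1CC[C@H]2[C@](C)(C=CC[C@]2(C)C(=O)O)[C@H]1CCOCc1ccccc1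
F4 | step 5 | (2S,3R)-2-[2-(benzyloxy)ethyl]-3-hydroxy-N,6,6-trimethoxy-N-methylhexanamide | CON(C)C(=O)[C@@H](CCOCc1ccccc1)[C@H](O)CCC(OC)OC
F5 | step 5 | methyl (4S,5R)-4-[2-(benzyloxy)ethyl]-5-hydroxy-8,8-dimethoxy-3-oxooctanoate | COC(=O)CC(=O)[C@@H](CCOCc1ccccc1)[C@H](O)CCC(OC)OC
F6 | step 5 | (5S,6R)-5-[2-(benzyloxy)ethyl]-6-(3,3-dimethoxypropyl)-4-hydroxy-5,6-dihydro-2H-pyran-2-one | O=C1C=C(O)[C@@H](CCOCc2ccccc2)[C@@H](CCC(OC)OC)O1
F7 | step 8 | (2Z,4R,5R)-4-[2-(benzyloxy)ethyl]-5-hydroxy-N,8,8-trimethoxy-N,3-dimethyloct-2-enamide | CON(C)C(=O)/C=C(C)\[C@@H](CCOCc1ccccc1)[C@H](O)CCC(OC)OC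
F8 | step 8 | (2Z,4R,5R)-5-(benzyloxy)-4-[2-(benzyloxy)ethyl]-N,8,8-trimethoxy-N,3-dimethyloct-2-enamide | CON(C)C(=O)/C=C(C)\[C@@H](CCOCc1ccccc1)[C@H](OCc1ccccc1)CCC(OC)OC
F9 | step 8 | (2Z,4R,5R)-5-(benzyloxy)-4-[2-(benzyloxy)ethyl]-8,8-dimethoxy-3-methyloct-2-enal | O=C/C=C(C)\[C@@H](CCOCc1ccccc1)[C@H](OCc1ccccc1)CCC(OC)OC
F10 | step 14 | mono-TBS ether of 20 (silyl on the primary oxygen) | O[C@@H]1CC[C@H]2[C@](C)(CCC[C@]2(C)C(=O)OC)[C@H]1CCO[Si](C)(C)C(C)(C)C
F11 | step 14 | TBS ether of 21 | O=C1CC[C@H]2[C@](C)(CCC[C@]2(C)C(=O)OC)[C@H]1CCO[Si](C)(C)C(C)(C)C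
F12 | step 14 | TBS ether of 22 | C=C1CC[C@H]2[C@](C)(CCC[C@]2(C)C(=O)OC)[C@H]1CCO[Si](C)(C)C(C)(C)C
F13 | step 15 | β-hydroxysilane from 21 (8-hydroxy-8-[(trimethylsilyl)methyl], either C8 epimer) | C[Si](C)(C)CC1(O)CC[C@H]2[C@](C)(CCC[C@]2(C)C(=O)OC)[C@H]1CCO
A1 | alternative 1 | methyl (S)-4a-methyl-2,5-dioxo-2,3,4,4a,5,6,7,8-octahydronaphthalene-1-carboxylate (4-carbomethoxy Wieland–Miescher ketone) | O=C1CC[C@]2(C)C(=O)CCCC2=C1C(=O)OC
A2 | alternative 1 | methyl 1,4a-dimethyl-2,5-dioxo-1,2,3,4,4a,5,6,7-octahydronaphthalene-1-carboxylate (4β-CO2Me, 10β-CH3, Δ5) | O=C1CC[C@]2(C)C(=O)CCC=C2[C@@]1(C)C(=O)OC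
A3 | alternative 2 | acyclic (Z,Z)-trienyl allylsilane (C19 and C12 as benzyl ethers, CH2SiMe3 on C8) | c1ccccc1COC/C(C)=C\CC/C(C)=C\CC/C(C[Si](C)(C)C)=C\CCOCc1ccccc1
A4 | alternative 2 | cis-fused 19-(benzyloxy)-8(17)-ene bicycle with 9β-(2-benzyloxyethyl) chain | C=C1CC[C@H]2[C@](C)(CCC[C@]2(C)COCc3ccccc3)[C@H]1CCOCc1ccccc1
A5 | alternative 3 | methyl (S)-1,3-dimethyl-4-oxocyclohex-2-ene-1-carboxylate | CC1=C[C@@](C)(C(=O)OC)CCC1=O
A6 | alternative 3 | (E)-{[6-(benzyloxy)-3-methylhexa-1,3-dien-2-yl]oxy}(tert-butyl)dimethylsilane | C=C(O[Si](C)(C)C(C)(C)C)/C(C)=C/CCOCc1ccccc1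
A7 | alternative 3 | cis-fused 1-oxo-7-silyloxy-Δ7 adduct (8-methyl, 9β-chain, 4β-CO2Me) | CC1=C(O[Si](C)(C)C(C)(C)C)C[C@H]2[C@](C)(C(=O)CC[C@]2(C)C(=O)OC)[C@H]1CCOCc1ccccc1
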